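**Plan**

- Retrosynthetic cuts: the acyl C–O bond of the 2‑methylbutanoate; the CH2–O–aryl ether bond to umbelliferone; then, in one stroke, the ring bond between the carbinol carbon and the CMe2 carbon together with the ring C=C. This [3+3] split gives ethyl 2‑acetyl‑3‑methylbut‑2‑enoate and an acrolein‑derived 3‑silyloxyallyl ylide.
- Enabling feature: in the cyclohexene ring the CMe2 carbon and the methyl‑bearing sp2 carbon are both bonded to the CH(CH2OAr) carbon. They are the β‑carbon and the acetyl carbon of an isopropylidene acetoacetate (a 1,3‑dielectrophile). The remaining ring arc CH(O)–CH2–CH= is a three‑carbon 1,3‑dinucleophile at the oxidation level of acrolein.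
- Forward order: acceptor and phosphonium salt are made separately; their union (γ‑Michael addition, then intramolecular Wittig) closes the only carbocycle. Desilylation, ketone reduction, a temporary bridged γ‑lactone, LiAlH4 reduction, Mitsunobu etherification and acylation follow.
- Stereochemistry: the carbinol centre comes from a catalyst‑controlled Corey–Bakshi–Shibata reduction of the racemic β,γ‑enone. The CH(CH2OAr) centre is then set by base‑mediated epimerisation funnelled through lactonisation, which only the cis isomer can undergo; this lactone ring is not in the target and is cleaved by LiAlH4. The acyl stereocentre is bought as (R)‑2‑methylbutanoic acid.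

Key step: step 3

Remark: 5 is used as an E/Z mixture and 8 and 9 are racemates (their SMILES carry no stereodescriptors); absolute configuration enters in step 5.

**Step 1**
Reactants: 1 ethyl acetoacetate; 2 acetone
Product: 3 ethyl 2‑acetyl‑3‑methylbut‑2‑enoate
Conditions: ZnCl2 (cat.), Ac2O, reflux
Reagents that add atoms: none
Why: Knoevenagel condensation of a ketone with a β‑keto ester, driven by acetic anhydride as water scavenger; the alkene carries two identical methyl groups, so no stereochemical issue arises.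

**Step 2**
Reactants: 4 acrolein
Product: 5 [3‑(tert‑butyldimethylsilyloxy)prop‑2‑en‑1‑yl]triphenylphosphonium trifluoromethanesulfonate (E/Z mixture)
Conditions: PPh3, TBSOTf, THF, −78 °C → rt; precipitation with Et2O under argon
Reagents that add atoms: triphenylphosphine, c1ccc(cc1)P(c1ccccc1)c1ccccc1; tert‑butyldimethylsilyl trifluoromethanesulfonate, CC(C)(C)[Si](C)(C)OS(=O)(=O)C(F)(F)F
Why: Phosphoniosilylation of an enal (conjugate addition of the phosphine, O‑silylation of the zwitterionic enolate) should give the β‑phosphonio silyl enol ether; the enol ether geometry is immaterial because it is lost in step 3.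

**Step 3**
Reactants: 3 ethyl 2‑acetyl‑3‑methylbut‑2‑enoate; 5 [3‑(tert‑butyldimethylsilyloxy)prop‑2‑en‑1‑yl]triphenylphosphonium trifluoromethanesulfonate
Product: 8 ethyl 5‑(tert‑butyldimethylsilyloxy)‑2,6,6‑trimethylcyclohexa‑2,4‑diene‑1‑carboxylate (racemic), via silyloxyallylidene ylide 6 (not isolated), via Michael adduct ylide 7 (not isolated)
Conditions: KN(SiMe3)2, THF, −78 °C; then 3, −78 °C → 65 °C
Reagents that add atoms: none
Why: Proposed new method: deprotonation of 5 gives ylide 6, whose silyloxy‑bearing γ‑carbon should add to the doubly activated β,β‑dimethyl terminus of 3 (C–C bond to the quaternary carbon); proton transfer from the new silyloxy‑bearing CH to the β‑keto ester enolate then regenerates an allylic ylide (7) and frees the methyl ketone, which closes the ring by intramolecular Wittig olefination (the ring C=C) with loss of Ph3P=O. The closest known reaction type is the cyclohexa‑1,3‑diene annulation of unsubstituted allylidenetriphenylphosphorane with alkylidene acetoacetates (γ‑Michael addition/intramolecular Wittig, known for acceptor 3 itself), whereas phosphoniosilylation‑derived ylides are so far known to react with aldehydes at the phosphorus‑bearing carbon. The six‑membered ring closes by 6‑exo‑trig attack of the ylide carbon on the acetyl carbonyl, and the olefination fixes the trisubstituted alkene at the position required, out of conjugation with the ester, which a cationic cyclisation could not guarantee. The only stereocentre formed, the ester‑bearing ring carbon, arises by uncontrolled protonation and is deliberately left racemic and epimerisable for the convergent lactonisation of step 6. The selectivity needed is γ‑ over α‑attack of the ylide and 1,4‑ over 1,2‑addition; the hindered, enolisable acetyl group flanked by a tetrasubstituted alkene resists direct Wittig reaction, the conjugate additions are reversible, and only the γ‑adduct can drain irreversibly through a six‑membered‑ring oxaphosphetane.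

**Step 4**
Reactants: 8 ethyl 5‑(tert‑butyldimethylsilyloxy)‑2,6,6‑trimethylcyclohexa‑2,4‑diene‑1‑carboxylate
Product: 9 ethyl 2,6,6‑trimethyl‑5‑oxocyclohex‑2‑ene‑1‑carboxylate (racemic)
Conditions: Bu4NF, AcOH, THF, −78 → 0 °C
Reagents that add atoms: none
Why: Fluoride desilylation releases a dienolate that is protonated kinetically at its α‑carbon under buffered conditions, which should give the β,γ‑unsaturated ketone with the ring alkene left where step 3 placed it.

**Step 5**
Reactants: 9 ethyl 2,6,6‑trimethyl‑5‑oxocyclohex‑2‑ene‑1‑carboxylate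
Product: 10 ethyl (1S,5R)‑5‑hydroxy‑2,6,6‑trimethylcyclohex‑2‑ene‑1‑carboxylate (cis) and 11 ethyl (1R,5R)‑5‑hydroxy‑2,6,6‑trimethylcyclohex‑2‑ene‑1‑carboxylate (trans), a mixture of C‑1 epimers carried on unseparated
Conditions: (S)‑1‑methyl‑3,3‑diphenyltetrahydro‑1H,3H‑pyrrolo[1,2‑c][1,3,2]oxazaborole [(S)‑Me‑CBS, 10 mol %], catecholborane, toluene, −40 → −20 °C; MeOH, pH 7 buffer
Reagents that add atoms: none
Why: Corey–Bakshi–Shibata reduction, in which the catalyst distinguishes the quaternary CMe2 flank (large) from the CH2 flank (small) and should deliver hydride to give the (R)‑carbinol from both enantiomers of 9 (the sense known for tert‑alkyl methyl ketones), so that the racemate is sorted into cis and trans epimers of one carbinol configuration; catecholborane spares the alkene and the ester.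

**Step 6**
Reactants: 10 ethyl (1S,5R)‑5‑hydroxy‑2,6,6‑trimethylcyclohex‑2‑ene‑1‑carboxylate; 11 ethyl (1R,5R)‑5‑hydroxy‑2,6,6‑trimethylcyclohex‑2‑ene‑1‑carboxylate
Product: 12 (1S,5R)‑2,8,8‑trimethyl‑6‑oxabicyclo[3.2.1]oct‑2‑en‑7‑one
Conditions: 1,8‑diazabicyclo[5.4.0]undec‑7‑ene (DBU, 0.5 equiv), toluene, 110 °C, 4 Å molecular sieves
Reagents that add atoms: none
Why: Base‑mediated epimerisation of the allylic ester α‑carbon through its dienolate, coupled to γ‑lactonisation that only the cis isomer can undergo, should funnel both epimers (and any conjugated alkene isomer formed reversibly) into one bridged lactone, whose bridgehead α‑carbon can no longer enolise (Bredt's rule) and so locks the CH centre relative to the carbinol centre.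

**Step 7**
Reactants: 12 (1S,5R)‑2,8,8‑trimethyl‑6‑oxabicyclo[3.2.1]oct‑2‑en‑7‑one
Product: 13 (1R,5S)‑5‑(hydroxymethyl)‑4,6,6‑trimethylcyclohex‑3‑en‑1‑ol
Conditions: LiAlH4, THF, 0 °C → rt
Reagents that add atoms: none
Why: Hydride reduction of the lactone opens the temporary ring to the cis diol without touching either stereocentre or the isolated trisubstituted alkene.

**Step 8**
Reactants: 13 (1R,5S)‑5‑(hydroxymethyl)‑4,6,6‑trimethylcyclohex‑3‑en‑1‑ol; 14 umbelliferone (7‑hydroxy‑2H‑chromen‑2‑one)
Product: 15 7‑{[(1S,5R)‑5‑hydroxy‑2,6,6‑trimethylcyclohex‑2‑en‑1‑yl]methoxy}‑2H‑chromen‑2‑one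
Conditions: PPh3, DIAD, THF, 0 °C → rt
Reagents that add atoms: none
Why: Mitsunobu etherification with an acidic phenol should take place at the primary carbinol only, the secondary hydroxyl next to the quaternary carbon being too hindered to be activated; substitution occurs at a CH2 group, so no stereocentre is involved.

**Step 9**
Reactants: 15 7‑{[(1S,5R)‑5‑hydroxy‑2,6,6‑trimethylcyclohex‑2‑en‑1‑yl]methoxy}‑2H‑chromen‑2‑one; 16 (R)‑2‑methylbutanoic acid
Product: 17 (1R,5S)‑4,6,6‑trimethyl‑5‑{[(2‑oxo‑2H‑chromen‑7‑yl)oxy]methyl}cyclohex‑3‑en‑1‑yl (2R)‑2‑methylbutanoate (target)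
Conditions: DCC, 4‑(dimethylamino)pyridine (DMAP, cat.), CH2Cl2, 0 °C → rt
Reagents that add atoms: none
Why: Steglich esterification acylates the hindered secondary alcohol under mild, nearly neutral conditions that should leave the α‑stereocentre of the acid and the coumarin lactone intact; the carbinol configuration is retained because the C–O bond of the alcohol is not broken.

**Compound list**

1 | ethyl acetoacetate | CCOC(=O)CC(C)=O | starting material
2 | acetone | CC(C)=O | starting material
3 | ethyl 2‑acetyl‑3‑methylbut‑2‑enoate | CCOC(=O)C(C(C)=O)=C(C)C | intermediate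
4 | acrolein | C=CC=O | starting material
5 | [3‑(tert‑butyldimethylsilyloxy)prop‑2‑en‑1‑yl]triphenylphosphonium trifluoromethanesulfonate (E/Z mixture) | CC(C)(C)[Si](C)(C)OC=CC[P+](c1ccccc1)(c1ccccc1)c1ccccc1.[O-]S(=O)(=O)C(F)(F)F | intermediate
6 | [3‑(tert‑butyldimethylsilyloxy)prop‑2‑en‑1‑ylidene]triphenylphosphorane (not isolated) | CC(C)(C)[Si](C)(C)OC=CC=P(c1ccccc1)(c1ccccc1)c1ccccc1 | intermediate
7 | ethyl 2‑acetyl‑4‑(tert‑butyldimethylsilyloxy)‑3,3‑dimethyl‑6‑(triphenyl‑λ5‑phosphanylidene)hex‑4‑enoate (not isolated) | CCOC(=O)C(C(C)=O)C(C)(C)C(O[Si](C)(C)C(C)(C)C)=CC=P(c1ccccc1)(c1ccccc1)c1ccccc1 | intermediate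
8 | ethyl 5‑(tert‑butyldimethylsilyloxy)‑2,6,6‑trimethylcyclohexa‑2,4‑diene‑1‑carboxylate (racemic) | CCOC(=O)C1C(C)=CC=C(O[Si](C)(C)C(C)(C)C)C1(C)C | intermediate
9 | ethyl 2,6,6‑trimethyl‑5‑oxocyclohex‑2‑ene‑1‑carboxylate (racemic) | CCOC(=O)C1C(C)=CCC(=O)C1(C)C | intermediate
10 | ethyl (1S,5R)‑5‑hydroxy‑2,6,6‑trimethylcyclohex‑2‑ene‑1‑carboxylate | O[C@@H]1CC=C(C)[C@H](C(=O)OCC)C1(C)C | intermediate
11 | ethyl (1R,5R)‑5‑hydroxy‑2,6,6‑trimethylcyclohex‑2‑ene‑1‑carboxylate | O[C@@H]1CC=C(C)[C@@H](C(=O)OCC)C1(C)C | intermediate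
12 | (1S,5R)‑2,8,8‑trimethyl‑6‑oxabicyclo[3.2.1]oct‑2‑en‑7‑one | O=C1O[C@@H]2CC=C(C)[C@H]1C2(C)C | intermediate
13 | (1R,5S)‑5‑(hydroxymethyl)‑4,6,6‑trimethylcyclohex‑3‑en‑1‑ol | O[C@@H]1CC=C(C)[C@H](CO)C1(C)C | intermediate
14 | umbelliferone (7‑hydroxy‑2H‑chromen‑2‑one) | Oc1ccc2ccc(=O)oc2c1 | starting material
15 | 7‑{[(1S,5R)‑5‑hydroxy‑2,6,6‑trimethylcyclohex‑2‑en‑1‑yl]methoxy}‑2H‑chromen‑2‑one | O[C@@H]1CC=C(C)[C@H](COc2ccc3ccc(=O)oc3c2)C1(C)C | intermediate
16 | (R)‑2‑methylbutanoic acid | CC[C@@H](C)C(=O)O | starting material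
17 | (1R,5S)‑4,6,6‑trimethyl‑5‑{[(2‑oxo‑2H‑chromen‑7‑yl)oxy]methyl}cyclohex‑3‑en‑1‑yl (2R)‑2‑methylbutanoate | CC[C@@H](C)C(=O)O[C@@H]1CC=C(C)[C@H](COc2ccc3ccc(=O)oc3c2)C1(C)C | target

**Totals**

Total step count: 9. Longest linear sequence: 8 steps (steps 1, 3–9 from ethyl acetoacetate, or steps 2, 3–9 from acrolein).

**Steps most likely to fail**

1. Step 3 (proposed new method). What may go wrong: the ylide reacts through its phosphorus‑bearing carbon instead of the silyloxy‑bearing terminus, the basic ylide deprotonates 3 at a γ‑methyl group, or the proton transfer that must regenerate the ylide at the hindered silyloxy‑substituted carbon is too slow. Fallback with known chemistry, setting out from 3 and returning at 9: 3 is annulated with the unsubstituted ylide from allyltriphenylphosphonium bromide and KN(SiMe3)2 in THF (the established cyclohexadiene annulation of this acceptor) to give ethyl 2,6,6‑trimethylcyclohexa‑2,4‑diene‑1‑carboxylate F1. The ring oxygen is then brought in at the diene terminus next to the CMe2 carbon by [4+2] photooxygenation (O2, tetraphenylporphyrin, hν, CH2Cl2, −20 °C) to the endoperoxide ethyl 1,8,8‑trimethyl‑2,3‑dioxabicyclo[2.2.2]oct‑5‑ene‑7‑carboxylate F2. Kornblum–DeLaMare rearrangement (Et3N, CH2Cl2) removes the only bridgehead hydrogen and gives the γ‑hydroxy enone ethyl 2‑hydroxy‑2,6,6‑trimethyl‑5‑oxocyclohex‑3‑ene‑1‑carboxylate F3. Reductive cleavage of the vinylogous α‑ketol (Zn dust, AcOH) with α‑protonation of the resulting dienol should give the β,γ‑enone 9.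

2. Step 5. What may go wrong: the substrate's own facial bias overrides the catalyst in the mismatched enantiomer, so that the wrong carbinol configuration is carried into step 6 as the mirror‑image lactone and the enantiomeric purity erodes; hydroboration of the ring alkene may also compete. Fallback, setting out from 9 and returning at 12: substrate‑controlled reduction (NaBH4, CeCl3·7H2O, MeOH, −78 °C; axial hydride delivery next to the gem‑dimethyl group) gives the racemic cis hydroxy ester, that is 10 together with its enantiomer ethyl (1R,5S)‑5‑hydroxy‑2,6,6‑trimethylcyclohex‑2‑ene‑1‑carboxylate F4. The conditions of step 6 convert this into the racemic lactone, 12 together with (1R,5S)‑2,8,8‑trimethyl‑6‑oxabicyclo[3.2.1]oct‑2‑en‑7‑one F5. The racemate is resolved by preparative chromatography on a chiral stationary phase (amylose tris(3,5‑dimethylphenylcarbamate)), and 12 re‑enters the route at step 7.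

3. Step 8. What may go wrong: intramolecular displacement by the cis secondary hydroxyl at the activated primary carbon (closure to a bridged bicyclic ether) outruns a slow intermolecular SN2 reaction at the β‑branched primary centre. Fallback, setting out from 13 and returning at 17, with the two hydroxyl groups differentiated before the ether is made: selective silylation of the primary alcohol (TBSCl, imidazole, CH2Cl2, 0 °C) gives (1R,5S)‑5‑{[(tert‑butyldimethylsilyl)oxy]methyl}‑4,6,6‑trimethylcyclohex‑3‑en‑1‑ol F6. Acylation with 16 (DCC, DMAP, CH2Cl2) gives (1R,5S)‑5‑{[(tert‑butyldimethylsilyl)oxy]methyl}‑4,6,6‑trimethylcyclohex‑3‑en‑1‑yl (2R)‑2‑methylbutanoate F7. Desilylation (HF·pyridine, THF) gives (1R,5S)‑5‑(hydroxymethyl)‑4,6,6‑trimethylcyclohex‑3‑en‑1‑yl (2R)‑2‑methylbutanoate F8, in which no free hydroxyl can cyclise. Mitsunobu etherification with 14 (PPh3, DIAD, THF) then gives 17.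

**Further compounds**

F1 | step 3 | ethyl 2,6,6‑trimethylcyclohexa‑2,4‑diene‑1‑carboxylate (racemic) | CCOC(=O)C1C(C)=CC=CC1(C)C
F2 | step 3 | ethyl 1,8,8‑trimethyl‑2,3‑dioxabicyclo[2.2.2]oct‑5‑ene‑7‑carboxylate (racemic, diastereomer mixture) | CCOC(=O)C1C2(C)C=CC(OO2)C1(C)C
F3 | step 3 | ethyl 2‑hydroxy‑2,6,6‑trimethyl‑5‑oxocyclohex‑3‑ene‑1‑carboxylate (racemic, diastereomer mixture) | CCOC(=O)C1C(C)(O)C=CC(=O)C1(C)C
F4 | step 5 | ethyl (1R,5S)‑5‑hydroxy‑2,6,6‑trimethylcyclohex‑2‑ene‑1‑carboxylate | O[C@H]1CC=C(C)[C@@H](C(=O)OCC)C1(C)C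
F5 | step 5 | (1R,5S)‑2,8,8‑trimethyl‑6‑oxabicyclo[3.2.1]oct‑2‑en‑7‑one | O=C1O[C@H]2CC=C(C)[C@@H]1C2(C)C
F6 | step 8 | (1R,5S)‑5‑{[(tert‑butyldimethylsilyl)oxy]methyl}‑4,6,6‑trimethylcyclohex‑3‑en‑1‑ol | O[C@@H]1CC=C(C)[C@H](CO[Si](C)(C)C(C)(C)C)C1(C)C
F7 | step 8 | (1R,5S)‑5‑{[(tert‑butyldimethylsilyl)oxy]methyl}‑4,6,6‑trimethylcyclohex‑3‑en‑1‑yl (2R)‑2‑methylbutanoate | CC[C@@H](C)C(=O)O[C@@H]1CC=C(C)[C@H](CO[Si](C)(C)C(C)(C)C)C1(C)C
F8 | step 8 | (1R,5S)‑5‑(hydroxymethyl)‑4,6,6‑trimethylcyclohex‑3‑en‑1‑yl (2R)‑2‑methylbutanoate | CC[C@@H](C)C(=O)O[C@@H]1CC=C(C)[C@H](CO)C1(C)C
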